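## The problem

Prebarbigerone is an isoflavone: a chromen-4-one (rings A and C) with a 2,4,5-trimethoxyphenyl group (ring B) on C3, a methoxy group on C7 and a 3-methylbut-2-enyl (prenyl) chain on C8. It has no stereocentre, and its only side-chain alkene ends in two identical methyl groups, so nothing stereochemical has to be set. The difficulty is regiochemistry and functional-group tolerance. Ring A carries four contiguous substituents (C4a, the C8a oxygen, the C8 chain, the C7 methoxy), and the chain sits in the crowded position between two oxygens, where direct prenylation of a finished 7-methoxyisoflavone is not a realistic option. The prenyl alkene is protonated to a tertiary cation by the acids normally used to close chromones, ring B is a very electron-rich arene that invites stray electrophiles and oxidants, and the finished pyranone opens at C2 with hydroxide. The feature that makes the plan possible is the position of C4a: it is ortho to the ring oxygen and para to the C7 methoxy group, while the only other carbon ortho to that oxygen is C8, which is already substituted. An acyl carbon tethered through the oxygen of a 2-substituted 3-methoxyphenyl ether can therefore reach exactly one ring carbon, and it is the most activated one. The side chain is carried as an allyl group through the acidic ring closure and extended to prenyl afterwards.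

## Retrosynthesis

**Side chain.** The target 16 is cut at the trisubstituted double bond of the prenyl group, giving the 8-allyl isoflavone 14 and 2-methylbut-2-ene 15, to be joined by cross-metathesis. Carrying the prenyl group from the start would expose it to the acid of the ring closure; an allyl group is not protonated under those conditions. The forward step only has to distinguish a terminal alkene from the conjugated, trisubstituted C2=C3 bond of the pyranone.

**Ring C.** Isoflavone 14 is cut at C4–C4a, which leads to the (Z)-3-aryloxy-2-arylacrylic acid 12, activated in the flask as its mixed anhydride 13. Two neighbouring cuts were weighed against this one: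
- Closing ring C at O1–C2 needs a 2-hydroxydeoxybenzoin, made by Lewis-acid acylation of an ortho-allyl phenol, which puts the allyl group at risk.
- Joining ring B at C3 by cross-coupling needs a 3-halochromone, made with an electrophilic halogen in the presence of the allyl alkene.

The C4–C4a cut removes the whole pyranone and leaves two arenes bridged by an acrylic acid. The forward reaction must acylate ring A at its single open ortho carbon and leave ring B and the allyl group alone.

**Acid.** Acid 12 comes from its methyl ester 11. The ester is needed earlier, to make the acrylate carbon skeleton by enolate chemistry. Its cleavage must not displace the β-aryloxy group.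

**Vinyl ether.** Ester 11 is cut at the O1–C2 bond into 2-allyl-3-methoxyphenol 6 and the (Z)-enol tosylate 10. This is the convergent cut: the two halves are of similar size and the bond forms by addition–elimination at the β-carbon of an acrylate. Adding the phenol to an alkynoate instead would leave the C3 aryl group to be introduced later. The forward step asks the phenoxide to attack carbon, not sulfur.

**Acrylate.** Tosylate 10 comes from the enol 9 of the α-formyl ester. Enol 9 is cut at the C2–C3 bond (chromone numbering) back to methyl arylacetate 8 and a formate ester, and 8 comes from the commercial acid 7. The one carbon added here becomes C2 of the chromone.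

**Ring A fragment.** Phenol 6 is cut at the aryl–allyl bond. A Claisen rearrangement of the allyl ether of 3-methoxyphenol 1 would deliver the allyl group mainly to the other ortho carbon, so the bond is made by directed metalation instead. The methoxymethyl ether 2 is lithiated between its two oxygens to give aryllithium 4, which is alkylated with allyl bromide 3 to give 5, and the acetal is then removed. Compounds 1, 3, 7 and 15 are commercial.

## Roads not taken

**Alternative 1:** Ring A is built by a Diels–Alder reaction that forms C5–C6 and C4a–C8a. The 2-prenylated silyloxydiene A1 would add to the terminal ynone A2, and loss of methanol on work-up would aromatise the adduct to the deoxybenzoin A3. A one-carbon amide acetal would then close ring C to 16.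
- Merits: every ring A substituent is placed by the polarity of the two partners, the prenyl group enters by simple C-alkylation, no acid strong enough to harm it is needed, and no late metathesis is required. The linear sequence would be shorter than in the chosen plan, and that is conceded.
- Weak points: A2 has a methylene flanked by an aryl ring and an ynone carbonyl, so it enolises and isomerises readily and is a polymerisable Michael acceptor. A1 is a fully substituted, hydrolytically labile ketene acetal whose hindered acetal carbon must bond to the internal alkyne carbon. The reaction can stop at the Mukaiyama–Michael stage or go astray by carbonyl addition. Neither partner can be bought.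
- Comparison: the chosen plan sets against the shorter linear sequence a set of stable, storable intermediates and reactions that each have close precedent on the same substrate type.

**Alternative 2:** Ring A is formed at C8–C8a and C6–C7. The ynol ether A5 would add across the diene made of the C4a=C8a bond and the vinyl group of pyranone A4 to give the racemic dihydrochromone A6, which a quinone oxidant would aromatise to 16.
- Merits: the route is convergent on paper, and the polarised ynol ether should place the methoxy and prenyl groups correctly.
- Weak points: the diene borrows a double bond from a 4-pyranone, a vinylogous ester with some aromatic stabilisation, so it is a reluctant diene. Ynol ethers and enones tend toward [2+2] addition or hydrolysis. A6 has a stereocentre that is made only to be destroyed, and the oxidation must spare the prenyl group and ring B. A4 and A5 each need their own multistep synthesis, and no close precedent exists.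
- Comparison: this road is not better than the chosen plan in any respect; the chosen ring closure is far better secured.

**Alternative 3:** Ring C is closed at C3–C4 by an intramolecular crossed benzoin reaction. A triazolium-derived carbene with an amidine base would turn the aldehyde of keto aldehyde A7 into an acyl anion equivalent that adds to the tethered aryl ketone, giving the racemic 3-hydroxyisoflavanone A8. Dehydration would give 16.
- Merits: the conditions are mild and non-acidic, so the prenyl group could be present from the beginning, and A7 is assembled convergently by an O-alkylation. The step count would be similar, and no ruthenium step is needed. This is a real advantage over the chosen plan.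
- Weak points: the acceptor is an ortho- and para-methoxylated aryl ketone, which is hindered and poorly electrophilic. Under the basic conditions the α-aryloxy ketone can enolise and condense with the aldehyde (the Rap–Stoermer pathway), which consumes A7 irreversibly. A8 still needs a separate dehydration of a tertiary benzylic alcohol next to a carbonyl, in the presence of the prenyl group.
- Comparison: the chosen plan sets against the mildness of this road a ring closure with no competing aldol channel, a single possible site of attack, and no adjustment of oxidation level afterwards.

Key step: step 9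

Remark on the chemistry: compounds 10–13 are drawn as the Z isomers expected from the chelation-controlled tosylation and a stereoretentive substitution. The geometry is not decisive, because the activated acid can rotate about the C2–C3 bond before ring closure.

## Route

Step 1
Reactants: 1 3-methoxyphenol
Product: 2 1-methoxy-3-(methoxymethoxy)benzene
Conditions: MOMCl, i-Pr2NEt, CH2Cl2, 0 °C to rt
Reagents that add atoms: chloromethyl methyl ether (MOMCl), COCCl
Why: O-alkylation of the phenol with an α-chloro ether (MOM protection); the acetal oxygen then acts with the methoxy group as a pair of ortho-directing groups in step 2.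

Step 2
Reactants: 2 1-methoxy-3-(methoxymethoxy)benzene; 3 allyl bromide
Product: 5 2-allyl-1-methoxy-3-(methoxymethoxy)benzene, via aryllithium 4 (not isolated)
Conditions: n-BuLi, THF, 0 °C to rt; then allyl bromide, −78 °C to rt
Reagents that add atoms: none
Why: Directed ortho-metalation: the proton between the OMe and OMOM groups is the one both oxygens direct lithium to, so 1,3-dioxygenated benzenes lithiate there as a rule; the aryllithium then displaces bromide from the allylic halide, and SN2 and SN2′ attack give the same allyl group.

Step 3
Reactants: 5 2-allyl-1-methoxy-3-(methoxymethoxy)benzene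
Product: 6 2-allyl-3-methoxyphenol
Conditions: HCl (cat.), MeOH, 40 °C
Reagents that add atoms: none
Why: Acid-catalysed acetal exchange (MOM cleavage) with methanol as acceptor; a monosubstituted allyl group ortho to the phenol should neither hydrate nor cyclise under dilute HCl at this temperature.

Step 4
Reactants: 7 2-(2,4,5-trimethoxyphenyl)acetic acid
Product: 8 methyl 2-(2,4,5-trimethoxyphenyl)acetate
Conditions: MeOH, H2SO4 (cat.), reflux
Reagents that add atoms: methanol, CO
Why: Fischer esterification; the methyl ester is the enolisable carboxyl derivative needed for the formylation.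

Step 5
Reactants: 8 methyl 2-(2,4,5-trimethoxyphenyl)acetate
Product: 9 methyl (Z)-3-hydroxy-2-(2,4,5-trimethoxyphenyl)acrylate (enol form of the α-formyl ester)
Conditions: NaH, HCO2Me, THF, 0 °C to rt; then aq. HCl
Reagents that add atoms: methyl formate, COC=O
Why: Crossed Claisen condensation (α-formylation) of an arylacetate with a non-enolisable formate, driven by deprotonation of the product; acidification should give the hydrogen-bonded Z enol.

Step 6
Reactants: 9 methyl (Z)-3-hydroxy-2-(2,4,5-trimethoxyphenyl)acrylate
Product: 10 methyl (Z)-2-(2,4,5-trimethoxyphenyl)-3-(tosyloxy)acrylate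
Conditions: TsCl, TMEDA, LiCl, MeCN, 0 °C
Reagents that add atoms: p-toluenesulfonyl chloride (TsCl), Cc1ccc(cc1)S(Cl)(=O)=O
Why: O-Sulfonylation of the enol; lithium chelation holds the enol oxygen and the ester carbonyl on the same side, so the tosylate should form with TsO cis to the ester (Z), while TMEDA takes up the HCl.

Step 7
Reactants: 6 2-allyl-3-methoxyphenol; 10 methyl (Z)-2-(2,4,5-trimethoxyphenyl)-3-(tosyloxy)acrylate
Product: 11 methyl (Z)-3-(2-allyl-3-methoxyphenoxy)-2-(2,4,5-trimethoxyphenyl)acrylate
Conditions: K2CO3, DMF, rt
Reagents that add atoms: none
Why: Nucleophilic vinylic substitution by addition–elimination: the phenoxide adds to the β-carbon of the β-sulfonyloxyacrylate and tosylate leaves from the ester-stabilised carbanion, with retention of geometry expected for so good a leaving group; any E isomer is carried on because both converge in step 9.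

Step 8
Reactants: 11 methyl (Z)-3-(2-allyl-3-methoxyphenoxy)-2-(2,4,5-trimethoxyphenyl)acrylate
Product: 12 (Z)-3-(2-allyl-3-methoxyphenoxy)-2-(2,4,5-trimethoxyphenyl)acrylic acid
Conditions: LiOH, THF/MeOH/H2O, rt; then aq. HCl to pH 3, 0 °C
Reagents that add atoms: none
Why: Saponification of the methyl ester, as is usual for 3-aryloxyacrylates; once the carboxylate has formed the β-carbon is no longer electrophilic, and cold acidification to pH 3 frees the acid without hydrolysing the enol ether.

Step 9
Reactants: 12 (Z)-3-(2-allyl-3-methoxyphenoxy)-2-(2,4,5-trimethoxyphenyl)acrylic acid
Product: 14 8-allyl-7-methoxy-3-(2,4,5-trimethoxyphenyl)chromen-4-one, via mixed anhydride 13 (not isolated)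
Conditions: (CF3CO)2O (3 equiv), CH2Cl2 (0.02 M), 0 °C to rt
Reagents that add atoms: none
Why: Intramolecular Friedel–Crafts acylation (electrophilic aromatic substitution), the known way from 3-aryloxyacrylic acids to chromones, here with a 2-aryl group so that an isoflavone results. (CF3CO)2O converts 12 into mixed anhydride 13, which reacts as such or after ionisation to an acylium ion; the β-oxygen makes that ion a ketene–oxocarbenium hybrid, ArO(+)=CH–C(Ar′)=C=O, with single-bond character between C2 and C3, so an E isomer can rotate into the reactive arrangement. The ring A carbon para to the methoxy group and ortho to the ether oxygen attacks the acyl carbon to form C4–C4a, and loss of the proton from the arenium ion restores ring A and gives the 4-pyranone. Ring C closes in a six-membered exo mode at the acyl carbon, the departing trifluoroacetate (or the acylium oxygen) lying outside the new ring. No stereocentre is formed. Site selectivity is required and is secured by the substrate: the second ortho carbon carries the allyl group, the carbon attacked is the most electron-rich one left on ring A, and ring B cannot be reached by the acyl carbon without forming a four-membered ring. Chemoselectivity toward the side chain rests on its being allyl: a monosubstituted alkene is not protonated by CF3CO2H at room temperature, whereas a prenyl group would give a tertiary cation. High dilution disfavours acylation of ring B of a second molecule.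

Step 10
Reactants: 14 8-allyl-7-methoxy-3-(2,4,5-trimethoxyphenyl)chromen-4-one; 15 2-methylbut-2-ene
Product: 16 prebarbigerone, 7-methoxy-8-(3-methylbut-2-enyl)-3-(2,4,5-trimethoxyphenyl)chromen-4-one
Conditions: second-generation Grubbs catalyst (H2IMes)(PCy3)Cl2Ru=CHPh (5 mol %), 2-methylbut-2-ene/CH2Cl2, 40 °C
Reagents that add atoms: none
Why: Olefin cross-metathesis of a terminal allylarene with an excess of a trisubstituted alkene, the standard conversion of allyl into prenyl: propene is lost and any crotyl intermediate is converted further by the excess alkene. The pyranone C2=C3 bond is trisubstituted, conjugated and electron-poor and should stay out of the catalytic cycle; the new alkene carries two methyl groups, so no geometric isomers arise.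

## Compound list

1 | 3-methoxyphenol | COc1cccc(O)c1 | starting material
2 | 1-methoxy-3-(methoxymethoxy)benzene | COCOc1cccc(OC)c1 | intermediate
3 | allyl bromide | C=CCBr | starting material
4 | [2-methoxy-6-(methoxymethoxy)phenyl]lithium | [Li]c1c(OC)cccc1OCOC | intermediate (not isolated)
5 | 2-allyl-1-methoxy-3-(methoxymethoxy)benzene | C=CCc1c(OC)cccc1OCOC | intermediate
6 | 2-allyl-3-methoxyphenol | C=CCc1c(O)cccc1OC | intermediate
7 | 2-(2,4,5-trimethoxyphenyl)acetic acid | COc1cc(OC)c(CC(=O)O)cc1OC | starting material
8 | methyl 2-(2,4,5-trimethoxyphenyl)acetate | COC(=O)Cc1cc(OC)c(OC)cc1OC | intermediate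
9 | methyl (Z)-3-hydroxy-2-(2,4,5-trimethoxyphenyl)acrylate | COC(=O)/C(=C\O)c1cc(OC)c(OC)cc1OC | intermediate
10 | methyl (Z)-2-(2,4,5-trimethoxyphenyl)-3-(tosyloxy)acrylate | COC(=O)/C(=C\OS(=O)(=O)c1ccc(C)cc1)c1cc(OC)c(OC)cc1OC | intermediate
11 | methyl (Z)-3-(2-allyl-3-methoxyphenoxy)-2-(2,4,5-trimethoxyphenyl)acrylate | COC(=O)/C(=C\Oc1cccc(OC)c1CC=C)c1cc(OC)c(OC)cc1OC | intermediate
12 | (Z)-3-(2-allyl-3-methoxyphenoxy)-2-(2,4,5-trimethoxyphenyl)acrylic acid | OC(=O)/C(=C\Oc1cccc(OC)c1CC=C)c1cc(OC)c(OC)cc1OC | intermediate
13 | (Z)-3-(2-allyl-3-methoxyphenoxy)-2-(2,4,5-trimethoxyphenyl)acrylic trifluoroacetic anhydride | O=C(OC(=O)C(F)(F)F)/C(=C\Oc1cccc(OC)c1CC=C)c1cc(OC)c(OC)cc1OC | intermediate (not isolated)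
14 | 8-allyl-7-methoxy-3-(2,4,5-trimethoxyphenyl)chromen-4-one | COc1cc(OC)c(-c2coc3c(CC=C)c(OC)ccc3c2=O)cc1OC | intermediate
15 | 2-methylbut-2-ene | CC=C(C)C | starting material
16 | prebarbigerone, 7-methoxy-8-(3-methylbut-2-enyl)-3-(2,4,5-trimethoxyphenyl)chromen-4-one | COc1cc(OC)c(-c2coc3c(CC=C(C)C)c(OC)ccc3c2=O)cc1OC | target

## Step count and risks

Total steps: 10. Longest linear sequence: 7 steps (steps 1, 2, 3, 7, 8, 9, 10 from phenol 1, or steps 4, 5, 6, 7, 8, 9, 10 from acid 7).

**Step 9 (key step).** The acyl donor is a vinylogous carbonate, stabilised by the β-oxygen and the α-aryl group, so ring closure may be slow. During the wait, three things can compete: acylation or trifluoroacetylation of ring B of a second molecule, acid-promoted cleavage of the aryl enol ether, and slow addition of CF3CO2H to the allyl group. A first adjustment within the step is the acid chloride with SnCl4 at low temperature. The fallback abandons the tethered acylation and forms C4–C4a intermolecularly. It sets out from acid 7, which is condensed with resorcinol in BF3·OEt2 at about 85 °C to give 1-(2,4-dihydroxyphenyl)-2-(2,4,5-trimethoxyphenyl)ethanone F1. Treatment with N,N-dimethylformamide dimethyl acetal and acidic work-up closes ring C to 7-hydroxy-3-(2,4,5-trimethoxyphenyl)chromen-4-one F2. O-Alkylation with allyl bromide 3 and K2CO3 gives 7-(allyloxy)-3-(2,4,5-trimethoxyphenyl)chromen-4-one F3. Claisen rearrangement in hot N,N-diethylaniline should move the allyl group mainly to C8, as is usual for 7-allyloxy benzopyranones, giving 8-allyl-7-hydroxy-3-(2,4,5-trimethoxyphenyl)chromen-4-one F4. Methylation with MeI and K2CO3 returns to the route at 14.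

**Step 7.** The phenoxide may attack sulfur instead of the β-carbon, since the enolate of 9 is a good leaving group; this would transfer the tosyl group to phenol 6 and return 9. Partial loss of alkene geometry is also possible but harmless. The fallback removes the competing site: it sets out from 9, which oxalyl chloride and catalytic DMF convert into methyl (Z)-3-chloro-2-(2,4,5-trimethoxyphenyl)acrylate F5. Displacement of chloride by phenol 6 with K2CO3 in DMF returns to the route at 11.

**Step 8.** Hydrolysis of a hindered, conjugated ester is slow, and hydroxide may instead add to the β-carbon and expel the aryloxide, reversing step 7. The fallback replaces the base-labile ester by an acid-labile one and sets out from acid 7: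
- Boc2O, DMAP and tert-butanol give tert-butyl 2-(2,4,5-trimethoxyphenyl)acetate F6.
- Formylation as in step 5 gives tert-butyl (Z)-3-hydroxy-2-(2,4,5-trimethoxyphenyl)acrylate F7.
- Tosylation as in step 6 gives tert-butyl (Z)-2-(2,4,5-trimethoxyphenyl)-3-(tosyloxy)acrylate F8.
- Coupling with phenol 6 as in step 7 gives tert-butyl (Z)-3-(2-allyl-3-methoxyphenoxy)-2-(2,4,5-trimethoxyphenyl)acrylate F9.
- Cleavage with CF3CO2H in CH2Cl2, with Et3SiH to trap the tert-butyl cation before it alkylates ring B, returns to the route at 12.

**Step 10.** A ruthenium hydride formed from the catalyst may move the allyl double bond into conjugation with ring A before metathesis, which would shorten the chain by one carbon. Exchange may also stop at the crotyl stage. The fallback builds the alkene by olefination and sets out from 14. Oxidative cleavage of the terminal alkene with catalytic OsO4, NaIO4 and 2,6-lutidine in aqueous dioxane gives 2-[7-methoxy-4-oxo-3-(2,4,5-trimethoxyphenyl)chromen-8-yl]acetaldehyde F10. A Wittig reaction with isopropylidenetriphenylphosphorane, made from isopropyltriphenylphosphonium iodide and n-BuLi, returns to the route at 16.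

## Further compounds

F1 | step 9 | 1-(2,4-dihydroxyphenyl)-2-(2,4,5-trimethoxyphenyl)ethanone | COc1cc(OC)c(CC(=O)c2ccc(O)cc2O)cc1OC
F2 | step 9 | 7-hydroxy-3-(2,4,5-trimethoxyphenyl)chromen-4-one | COc1cc(OC)c(-c2coc3cc(O)ccc3c2=O)cc1OC
F3 | step 9 | 7-(allyloxy)-3-(2,4,5-trimethoxyphenyl)chromen-4-one | COc1cc(OC)c(-c2coc3cc(OCC=C)ccc3c2=O)cc1OC
F4 | step 9 | 8-allyl-7-hydroxy-3-(2,4,5-trimethoxyphenyl)chromen-4-one | COc1cc(OC)c(-c2coc3c(CC=C)c(O)ccc3c2=O)cc1OC
F5 | step 7 | methyl (Z)-3-chloro-2-(2,4,5-trimethoxyphenyl)acrylate | COC(=O)/C(=C\Cl)c1cc(OC)c(OC)cc1OC
F6 | step 8 | tert-butyl 2-(2,4,5-trimethoxyphenyl)acetate | COc1cc(OC)c(CC(=O)OC(C)(C)C)cc1OC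
F7 | step 8 | tert-butyl (Z)-3-hydroxy-2-(2,4,5-trimethoxyphenyl)acrylate | CC(C)(C)OC(=O)/C(=C\O)c1cc(OC)c(OC)cc1OC
F8 | step 8 | tert-butyl (Z)-2-(2,4,5-trimethoxyphenyl)-3-(tosyloxy)acrylate | CC(C)(C)OC(=O)/C(=C\OS(=O)(=O)c1ccc(C)cc1)c1cc(OC)c(OC)cc1OC
F9 | step 8 | tert-butyl (Z)-3-(2-allyl-3-methoxyphenoxy)-2-(2,4,5-trimethoxyphenyl)acrylate | CC(C)(C)OC(=O)/C(=C\Oc1cccc(OC)c1CC=C)c1cc(OC)c(OC)cc1OC
F10 | step 10 | 2-[7-methoxy-4-oxo-3-(2,4,5-trimethoxyphenyl)chromen-8-yl]acetaldehyde | COc1cc(OC)c(-c2coc3c(CC=O)c(OC)ccc3c2=O)cc1OC
A1 | alternative 1 | [(1E)-1,3-dimethoxy-2-(3-methylbut-2-enyl)buta-1,3-dienyl]oxy(trimethyl)silane | CO/C(O[Si](C)(C)C)=C(/CC=C(C)C)C(OC)=C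
A2 | alternative 1 | 1-(2,4,5-trimethoxyphenyl)but-3-yn-2-one | C#CC(=O)Cc1cc(OC)c(OC)cc1OC
A3 | alternative 1 | 1-[2-hydroxy-4-methoxy-3-(3-methylbut-2-enyl)phenyl]-2-(2,4,5-trimethoxyphenyl)ethanone | COc1cc(OC)c(CC(=O)c2ccc(OC)c(CC=C(C)C)c2O)cc1OC
A4 | alternative 2 | 5-ethenyl-3-(2,4,5-trimethoxyphenyl)pyran-4-one | C=CC1=COC=C(c2cc(OC)c(OC)cc2OC)C1=O
A5 | alternative 2 | 1-methoxy-5-methylhex-4-en-1-yne | COC#CCC=C(C)C
A6 | alternative 2 | 7-methoxy-8-(3-methylbut-2-enyl)-3-(2,4,5-trimethoxyphenyl)-6,8a-dihydrochromen-4-one (racemic) | COC1=C(CC=C(C)C)C2OC=C(c3cc(OC)c(OC)cc3OC)C(=O)C2=CC1
A7 | alternative 3 | 4-methoxy-3-(3-methylbut-2-enyl)-2-[2-oxo-2-(2,4,5-trimethoxyphenyl)ethoxy]benzaldehyde | O=Cc1ccc(OC)c(CC=C(C)C)c1OCC(=O)c1cc(OC)c(OC)cc1OC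
A8 | alternative 3 | 3-hydroxy-7-methoxy-8-(3-methylbut-2-enyl)-3-(2,4,5-trimethoxyphenyl)chroman-4-one (racemic) | COc1cc(OC)c(C2(O)COc3c(CC=C(C)C)c(OC)ccc3C2=O)cc1OC
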